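## Structural features

- The target is an oxolane ring O1–C2–C3–C4–C5. C2 carries a 3,4-dimethoxyphenyl group, C3 a CH2–O–(3,4-dimethoxybenzoyl) arm, C4 a free hydroxyl, and C5 is a methylene.
- C2 (R), C3 (S) and C4 (R) are contiguous and all three substituents lie on one face of the ring (all-cis). This is the least stable arrangement, so no centre can be set by equilibration.
- Fragile points: the C2–O1 bond is a 4-alkoxybenzylic ether (acid ionisation would epimerise C2; hydrogenolysis and quinone oxidants threaten it). The primary aroyl ester can shift to the cis 4-hydroxyl under base. Whenever the C3 arm stands at the aldehyde or ester level, C3 can epimerise and O4 or O1 can be lost by β-elimination.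
- The real difficulty is the cis,cis triad on a five-membered ring, not the ring or the ester.
- Feature exploited by the key step: O1–C2(aryl)–C3(–CH2O)–C4(OH)–C5 is a 1-C-aryl pentopyranose whose sugar carbon C2 has been pushed out of the ring (O1 = O5, C2 = C1, C3 = C3, C4 = C4, C5 = C5, exocyclic CH2O = sugar C2). C4 (R) of the target has the spatial arrangement of C4 (S) of L-arabinose, and in the 1,2-trans C-aryl L-arabinopyranoside the aryl group, O3 and O4 lie on one face.
- In one sentence: the route is a semipinacol ring contraction of a six-membered C-aryl L-arabinopyranoside 3-sulfonate to the oxolane. This sentence does not fit an aldol/etherification route.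

## Logic of the disconnections

**15 ⇒ 14 ⇒ 12 + 13.** The O–Si bond at O4 and then the acyl C–O bond of the primary ester are cut. The ester is base-labile and can migrate to O4, so it is installed last on the only free hydroxyl while O4 is capped. The demand is an O4 cap that survives hydride and comes off without base and without strong acid.

**12 ⇒ 9 (key).** The oxolane bond C2–C3 (sugar C1–C3) is cut, and the sugar bonds C1–C2 and C3–O(sulfonate) are restored, which turns the five-membered ring into a six-membered one. The three all-cis centres become centres of a pyranoside chair with equatorial aryl, equatorial O2 and O3 and axial O4, the stable arrangement of a chiral-pool sugar. The forward step needs O2 as an alkoxide, O3 as an equatorial leaving group, O4 capped, and reduction of aldehyde 11 in the same flask.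

**9 ⇒ 8 ⇒ 7.** The Si–O bond at O4 and the S–O bond at O3 are cut. The cis-3,4-diol of 7 is differentiated through its equatorial and axial oxygens. The demand is sulfonylation at O3 only.

**7 ⇒ 6 ⇒ 5.** The acetonide C–O bonds and the pivalate C–O bond are cut. In 5 only O2 is free, so acylation there needs no selectivity. The acyl group must not migrate and must fall to hydride in the key step.

**5 ⇒ 4.** The ring bond C1–O5 is cut. The forward closure runs through a benzylic cation, so both C1 epimers of 4 converge. The demand is an acid mild enough to spare the acetonide.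

**4 ⇒ 2 + 3.** The C1–aryl bond is cut. A masked aldehyde (lactol) accepts the aryl nucleophile; no stereocontrol is needed at C1.

**2 ⇒ 1.** The acetonide is cut. The protected cis-vicinal diol of 1 in its pyranose form is O3/O4, which leaves O1 and O2 free.

## Other disconnections considered

**Alternative 1:** The ring ether bond O1–C5 and the C2–C3 bond are cut (the first idea that comes to mind).
- Forward: an auxiliary-controlled anti-aldol with 3,4-dimethoxybenzaldehyde and reduction give diol A1. Epoxidation of its vinyl group gives A2, and the C2 hydroxyl closes the ring on the terminal epoxide carbon.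
- Ground for rejection: the three centres are set in separate events. The C4 centre depends on facial selection at a monosubstituted vinyl group with only homoallylic hydroxyls to direct it. The closure is a 5-endo opening that competes with 4-exo opening and with the primary hydroxyl. An auxiliary must be put on and removed.
- In the chosen plan every centre has a structural origin and is carried through by a concerted shift.

**Alternative 2:** The C4–H bond is cut.
- Forward: a ketoreductase (enzyme class) reduces racemic keto ester A3, available from a cinnamate and a glycolate by oxa-Michael/Dieckmann reaction, to hydroxy ester A4 with dynamic resolution at C3.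
- Ground for rejection: C3 is stereolabile but C2 is not, because reopening by retro-oxa-Michael would have to pass through a doubly stabilised enolate at neutral pH. At most half of the material could converge.
- The all-cis product also requires reduction of the minor 2,3-cis keto tautomer, and which tautomer an enzyme accepts cannot be argued from the structure. A4 keeps an epimerisable C3.
- This plan is shorter but not defensible from mechanism.

**Alternative 3:** The C2–C3 bond is cut.
- Forward: Lewis-acid-mediated 1,3 oxygen-to-carbon rearrangement (seven-to-five ring contraction) of enantioenriched vinyl acetal A5 to aldehyde A6.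
- Ground for rejection: the step passes through an oxocarbenium/enolate pair, so the C2/C3 relation depends on how the pair recombines. Its relation to the C4 silyloxy group rests on a small allylic bias.
- A6 is released into a Lewis-acidic medium where it could epimerise at C3 or lose silanol. A5 needs an extra enantioselective desymmetrisation.
- The chosen contraction transmits configuration from sp3 centres by a stereospecific 1,2-shift and reduces the aldehyde at once.

Key step: step 8

Remark: six-membered sugar-derived intermediates are numbered as carbohydrates (C1 bears the aryl group, O5 is the ring oxygen); L-arabinose is taken as its crystalline β-pyranose.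

## Steps

Step 1
Reactants: 1 L-arabinose
Product: 2 3,4-O-isopropylidene-β-L-arabinopyranose
Conditions: 2,2-dimethoxypropane (1.5 equiv), p-TsOH·H2O (cat.), DMF, rt; Et3N quench
Reagents that add atoms: 2,2-dimethoxypropane, COC(C)(C)OC
Why: Acid-catalysed transacetalisation (acetonide formation): in the pyranose form O3/O4 are cis-vicinal; the dioxolane forms there and the anomeric OH and O2 stay free; no stereocentre is touched.

Step 2
Reactants: 2 3,4-O-isopropylidene-β-L-arabinopyranose; 3 (3,4-dimethoxyphenyl)magnesium bromide (commercial THF solution)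
Product: 4 (1RS)-1-C-(3,4-dimethoxyphenyl)-3,4-O-isopropylidene-L-arabinitol (open-chain 1,2,5-triol, both C1 epimers)
Conditions: 3 (4 equiv), THF, 0 °C to rt; sat. aq. NH4Cl
Reagents that add atoms: none
Why: Grignard addition to the open-chain aldehyde released from the magnesium lactolate of 2 (two equivalents of 3 are consumed as base by the two hydroxyls); the new carbinol centre C1 forms without reliable control, which is harmless because step 3 erases it.

Step 3
Reactants: 4 (1RS)-1-C-(3,4-dimethoxyphenyl)-3,4-O-isopropylidene-L-arabinitol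
Product: 5 (1S)-1,5-anhydro-1-C-(3,4-dimethoxyphenyl)-3,4-O-isopropylidene-L-arabinitol (six-membered C-glycoside, aryl equatorial and trans to the free 2-OH)
Conditions: p-TsOH·H2O (5 mol%), 4 Å MS, CH2Cl2, 0 °C to rt; Et3N quench
Reagents that add atoms: none
Why: Acid-catalysed cyclodehydration through the 4-methoxy-stabilised benzylic cation (SN1): O3 and O4 are tied in the acetonide and O2 could only give an epoxide that reopens, so O5–H closes the six-membered ring. Both C1 epimers of 4 pass through the same planar cation, and reversible ionisation should funnel them to the isomer with equatorial aryl trans to O2 (1S).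

Step 4
Reactants: 5 (1S)-1,5-anhydro-1-C-(3,4-dimethoxyphenyl)-3,4-O-isopropylidene-L-arabinitol
Product: 6 (1S)-1,5-anhydro-1-C-(3,4-dimethoxyphenyl)-3,4-O-isopropylidene-2-O-pivaloyl-L-arabinitol
Conditions: PivCl (1.5 equiv), pyridine, DMAP (cat.), CH2Cl2, 0 °C to rt
Reagents that add atoms: pivaloyl chloride, CC(C)(C)C(Cl)=O
Why: Nucleophile-catalysed acylation of the only free hydroxyl; the pivalate is chosen because it resists O2-to-O3 acyl shift in step 6 and is cleaved by hydride in step 8.

Step 5
Reactants: 6 (1S)-1,5-anhydro-1-C-(3,4-dimethoxyphenyl)-3,4-O-isopropylidene-2-O-pivaloyl-L-arabinitol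
Product: 7 (1S)-1,5-anhydro-1-C-(3,4-dimethoxyphenyl)-2-O-pivaloyl-L-arabinitol (3,4-diol)
Conditions: AcOH/H2O 4:1, 45 °C
Reagents that add atoms: none
Why: Aqueous-acid hydrolysis of the cis-fused acetonide; the pivalate is stable to aqueous acetic acid, and benzylic ionisation at C1 is disfavoured by the adjacent acyloxy-bearing carbon.

Step 6
Reactants: 7 (1S)-1,5-anhydro-1-C-(3,4-dimethoxyphenyl)-2-O-pivaloyl-L-arabinitol
Product: 8 (1S)-1,5-anhydro-1-C-(3,4-dimethoxyphenyl)-2-O-pivaloyl-3-O-(4-methylbenzenesulfonyl)-L-arabinitol (4-OH free)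
Conditions: Bu2SnO (0.1 equiv), TsCl (1.2 equiv), i-Pr2NEt (1.5 equiv), CH2Cl2, rt
Reagents that add atoms: p-toluenesulfonyl chloride, Cc1ccc(cc1)S(Cl)(=O)=O
Why: Tin-mediated regioselective sulfonylation: the cis-3,4-diol forms a five-membered stannylene acetal whose equatorial oxygen (O3) is the nucleophilic one, so the tosylate enters at O3 and the axial O4–H remains; no stereocentre is changed.

Step 7
Reactants: 8 (1S)-1,5-anhydro-1-C-(3,4-dimethoxyphenyl)-2-O-pivaloyl-3-O-(4-methylbenzenesulfonyl)-L-arabinitol
Product: 9 (1S)-1,5-anhydro-4-O-(tert-butyldimethylsilyl)-1-C-(3,4-dimethoxyphenyl)-2-O-pivaloyl-3-O-(4-methylbenzenesulfonyl)-L-arabinitol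
Conditions: TBSOTf (1.5 equiv), 2,6-lutidine (2.5 equiv), CH2Cl2, 0 °C to rt
Reagents that add atoms: tert-butyldimethylsilyl trifluoromethanesulfonate, CC(C)(C)[Si](C)(C)OS(=O)(=O)C(F)(F)F
Why: Silylation of the hindered axial hydroxyl with a silyl triflate under buffered conditions; the silyl ether blocks O4 so that it cannot act as an alkoxide trigger in step 8.

Step 8
Reactants: 9 (1S)-1,5-anhydro-4-O-(tert-butyldimethylsilyl)-1-C-(3,4-dimethoxyphenyl)-2-O-pivaloyl-3-O-(4-methylbenzenesulfonyl)-L-arabinitol
Product: 12 [(2R,3R,4R)-4-[(tert-butyldimethylsilyl)oxy]-2-(3,4-dimethoxyphenyl)oxolan-3-yl]methanol, via lithium 2-alkoxide 10 (not isolated), via oxolane-3-carbaldehyde 11 (not isolated)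
Conditions: LiBHEt3 (5 equiv, 1 M in THF), THF, 0 °C to rt; H2O quench at 0 °C
Reagents that add atoms: none
Why: Lithium triethylborohydride first reduces the pivalate and so unveils lithium alkoxide 10 in the flask. In the chair of 10 the aryl group, O2 and the tosylate are equatorial and the silyloxy group is axial, so the ring bond C1–C2 is antiperiplanar to C3–OTs; pushed by the alkoxide, C1 migrates from C2 to C3 as tosylate leaves and C2 becomes the formyl carbon of 11 (semipinacol rearrangement with ring contraction). The closest known reaction type is the hydride-induced ring contraction of trans-diequatorial pyranoside hydroxy sulfonates to branched-chain furanosides with reduction of the aldehyde in the same flask. The oxolane ring is closed by this 1,2-shift inside the six-membered ring through a three-centre transition state, not by an end-to-end cyclisation. C3 of the oxolane is set by inversion at the sulfonate carbon, which places the formyl branch on the face the tosylate occupied, cis to aryl and silyloxy; C2 is the migrating carbon and keeps its configuration, and C4 is not touched. Excess hydride reduces 11 at once to the alkoxide of 12, before the all-cis aldehyde can epimerise at C3 or eliminate O4 or O1. The step needs migration of C1 and not of C5, and migration instead of epoxide closure, hydride shift or hydride displacement: the silyl cap leaves O4 without a push for C5, the equatorial aryl group locks the chair in which O2 cannot reach the backside of C3 and the axial C2–H is gauche to the leaving group, and the electron-rich benzylic, oxygen-bearing C1 is a good migrating group.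

Step 9
Reactants: 12 [(2R,3R,4R)-4-[(tert-butyldimethylsilyl)oxy]-2-(3,4-dimethoxyphenyl)oxolan-3-yl]methanol; 13 3,4-dimethoxybenzoyl chloride
Product: 14 [(2R,3R,4R)-4-[(tert-butyldimethylsilyl)oxy]-2-(3,4-dimethoxyphenyl)oxolan-3-yl]methyl 3,4-dimethoxybenzoate
Conditions: Et3N (2 equiv), DMAP (0.1 equiv), CH2Cl2, 0 °C to rt
Reagents that add atoms: none
Why: Nucleophile-catalysed O-acylation of the only free, primary hydroxyl with an acid chloride; no stereocentre is involved.

Step 10
Reactants: 14 [(2R,3R,4R)-4-[(tert-butyldimethylsilyl)oxy]-2-(3,4-dimethoxyphenyl)oxolan-3-yl]methyl 3,4-dimethoxybenzoate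
Product: 15 [(2R,3S,4R)-2-(3,4-dimethoxyphenyl)-4-hydroxyoxolan-3-yl]methyl 3,4-dimethoxybenzoate
Conditions: HF·pyridine, pyridine, THF, 0 °C to rt
Reagents that add atoms: none
Why: Fluoride-mediated Si–O cleavage under buffered, weakly acidic conditions: no base is present to drive the aroyl group to the cis 4-hydroxyl, and the acidity is too low to ionise the benzylic C2–O1 bond, so the three stereocentres stay as set (the C3 descriptor changes from R to S only because the silyl group leaves O4).

## Compound list

1 | L-arabinose (β-L-arabinopyranose) | O[C@H]1OC[C@H](O)[C@H](O)[C@H]1O | starting material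
2 | 3,4-O-isopropylidene-β-L-arabinopyranose | CC1(C)O[C@H]2CO[C@H](O)[C@H](O)[C@H]2O1 | intermediate
3 | (3,4-dimethoxyphenyl)magnesium bromide | COc1ccc([Mg]Br)cc1OC | starting material
4 | (1RS)-1-C-(3,4-dimethoxyphenyl)-3,4-O-isopropylidene-L-arabinitol | COc1ccc(cc1OC)C(O)[C@H](O)[C@H]1OC(C)(C)O[C@H]1CO | intermediate
5 | (1S)-1,5-anhydro-1-C-(3,4-dimethoxyphenyl)-3,4-O-isopropylidene-L-arabinitol | COc1ccc(cc1OC)[C@@H]1OC[C@@H]2OC(C)(C)O[C@@H]2[C@H]1O | intermediate
6 | (1S)-1,5-anhydro-1-C-(3,4-dimethoxyphenyl)-3,4-O-isopropylidene-2-O-pivaloyl-L-arabinitol | COc1ccc(cc1OC)[C@@H]1OC[C@@H]2OC(C)(C)O[C@@H]2[C@H]1OC(=O)C(C)(C)C | intermediate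
7 | (1S)-1,5-anhydro-1-C-(3,4-dimethoxyphenyl)-2-O-pivaloyl-L-arabinitol | COc1ccc(cc1OC)[C@@H]1OC[C@H](O)[C@H](O)[C@H]1OC(=O)C(C)(C)C | intermediate
8 | (1S)-1,5-anhydro-1-C-(3,4-dimethoxyphenyl)-2-O-pivaloyl-3-O-(4-methylbenzenesulfonyl)-L-arabinitol | COc1ccc(cc1OC)[C@@H]1OC[C@H](O)[C@H](OS(=O)(=O)c2ccc(C)cc2)[C@H]1OC(=O)C(C)(C)C | intermediate
9 | (1S)-1,5-anhydro-4-O-(tert-butyldimethylsilyl)-1-C-(3,4-dimethoxyphenyl)-2-O-pivaloyl-3-O-(4-methylbenzenesulfonyl)-L-arabinitol | COc1ccc(cc1OC)[C@@H]1OC[C@H](O[Si](C)(C)C(C)(C)C)[C@H](OS(=O)(=O)c2ccc(C)cc2)[C@H]1OC(=O)C(C)(C)C | intermediate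
10 | lithium 2-alkoxide of (1S)-1,5-anhydro-4-O-(tert-butyldimethylsilyl)-1-C-(3,4-dimethoxyphenyl)-3-O-(4-methylbenzenesulfonyl)-L-arabinitol | COc1ccc(cc1OC)[C@@H]1OC[C@H](O[Si](C)(C)C(C)(C)C)[C@H](OS(=O)(=O)c2ccc(C)cc2)[C@H]1[O-].[Li+] | intermediate (not isolated)
11 | (2R,3R,4R)-4-[(tert-butyldimethylsilyl)oxy]-2-(3,4-dimethoxyphenyl)oxolane-3-carbaldehyde | O=C[C@H]1[C@@H](O[Si](C)(C)C(C)(C)C)CO[C@H]1c1ccc(OC)c(OC)c1 | intermediate (not isolated)
12 | [(2R,3R,4R)-4-[(tert-butyldimethylsilyl)oxy]-2-(3,4-dimethoxyphenyl)oxolan-3-yl]methanol | OC[C@H]1[C@@H](O[Si](C)(C)C(C)(C)C)CO[C@H]1c1ccc(OC)c(OC)c1 | intermediate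
13 | 3,4-dimethoxybenzoyl chloride | COc1ccc(cc1OC)C(Cl)=O | starting material
14 | [(2R,3R,4R)-4-[(tert-butyldimethylsilyl)oxy]-2-(3,4-dimethoxyphenyl)oxolan-3-yl]methyl 3,4-dimethoxybenzoate | COc1ccc(C(=O)OC[C@H]2[C@@H](O[Si](C)(C)C(C)(C)C)CO[C@H]2c2ccc(OC)c(OC)c2)cc1OC | intermediate
15 | [(2R,3S,4R)-2-(3,4-dimethoxyphenyl)-4-hydroxyoxolan-3-yl]methyl 3,4-dimethoxybenzoate | COc1ccc(C(=O)OC[C@H]2[C@@H](O)CO[C@H]2c2ccc(OC)c(OC)c2)cc1OC | target

## Step count and least certain steps

Total steps: 10. Longest linear sequence: 10 steps (1 to 15).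

**Step 8 (key).**
- What may go wrong: after pivalate cleavage, alkoxide 10 may close onto C3 from a twist conformer (epoxide formation and hydride opening to deoxy products). Hydride may also attack the sulfonate directly, or the silyl group may shift from O4 to the new primary alkoxide. The cause is that migration must build positive charge at a carbon flanked by two oxygen-bearing carbons.
- Fallback (Lewis-acid-triggered, stepwise rearrangement in place of the hydride cascade): it sets out from 9. DIBAL-H in CH2Cl2 at −78 °C removes the pivalate and gives the hydroxy tosylate (1S)-1,5-anhydro-4-O-(tert-butyldimethylsilyl)-1-C-(3,4-dimethoxyphenyl)-3-O-(4-methylbenzenesulfonyl)-L-arabinitol F1. Et3Al in CH2Cl2 (−78 to 0 °C) then makes the aluminium alkoxide and assists sulfonate departure (organoaluminium-promoted pinacol-type 1,2-shift). The aluminium alkoxide is a poor nucleophile for epoxide closure and no displacing hydride is present. DIBAL-H at −78 °C reduces aldehyde 11 as it forms, and the route is rejoined at 12.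

**Step 3.**
- What may go wrong: the benzylic cation may undergo a pinacol-type hydride shift from C2 to a benzyl ketone, alkylate a second dimethoxyphenyl ring, or the acid may scramble the acetonide. The cause is that the cation has a free vicinal hydroxyl and the ring to be closed is six-membered.
- Fallback (oxidation then ionic reduction, no benzylic alcohol ionisation): it sets out from 4. DDQ in dioxane oxidises the electron-rich benzylic alcohol selectively to the aryl ketone, which closes to the cyclic hemiketal 1-C-(3,4-dimethoxyphenyl)-3,4-O-isopropylidene-L-arabinopyranose F2. Et3SiH/BF3·OEt2 in CH2Cl2/MeCN at −40 °C reduces the aryl-stabilised oxocarbenium ion by axial hydride delivery, which places the aryl group equatorial, and the route is rejoined at 5.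

**Step 6.**
- What may go wrong: sulfonylation at the axial O4, or shift of the pivaloyl group from O2 to O3 under tin/base. The cause is that the bulky pivalate flanks O3.
- Fallback (sulfonate first, no acyl neighbour; O2/O4 told apart afterwards by equatorial versus axial reactivity): it sets out from 5.
  - AcOH/H2O removes the acetonide and gives the triol (1S)-1,5-anhydro-1-C-(3,4-dimethoxyphenyl)-L-arabinitol F3.
  - Bu2SnO/TsCl sulfonylates the equatorial O3 of the cis-diol and gives (1S)-1,5-anhydro-1-C-(3,4-dimethoxyphenyl)-3-O-(4-methylbenzenesulfonyl)-L-arabinitol F4.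
  - BzCl/pyridine at −40 °C acylates the equatorial O2 in preference to the axial O4 and gives (1S)-1,5-anhydro-2-O-benzoyl-1-C-(3,4-dimethoxyphenyl)-3-O-(4-methylbenzenesulfonyl)-L-arabinitol F5.
  - TBSOTf/2,6-lutidine gives (1S)-1,5-anhydro-2-O-benzoyl-4-O-(tert-butyldimethylsilyl)-1-C-(3,4-dimethoxyphenyl)-3-O-(4-methylbenzenesulfonyl)-L-arabinitol F6.
  - Under the conditions of step 8, F6 loses its benzoate to the same alkoxide 10, and the route is rejoined at 12.

**Step 10.**
- What may go wrong: shift of the aroyl group to the freshly liberated cis 4-hydroxyl, or ionisation at C2 if the medium is too acidic.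
- Fallback (desilylate before the ester exists): it sets out from 12. TBAF in THF gives the diol (3R,4S,5R)-5-(3,4-dimethoxyphenyl)-4-(hydroxymethyl)oxolan-3-ol F7. Regioselective acylation of the primary hydroxyl with 13 (2,4,6-collidine, CH2Cl2, −40 °C) then gives the target directly, and the route is rejoined at 15.

## Further compounds

F1 | step 8 | (1S)-1,5-anhydro-4-O-(tert-butyldimethylsilyl)-1-C-(3,4-dimethoxyphenyl)-3-O-(4-methylbenzenesulfonyl)-L-arabinitol | COc1ccc(cc1OC)[C@@H]1OC[C@H](O[Si](C)(C)C(C)(C)C)[C@H](OS(=O)(=O)c2ccc(C)cc2)[C@H]1O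
F2 | step 3 | 1-C-(3,4-dimethoxyphenyl)-3,4-O-isopropylidene-L-arabinopyranose (cyclic hemiketal, both anomers) | COc1ccc(cc1OC)C1(O)OC[C@@H]2OC(C)(C)O[C@@H]2[C@H]1O
F3 | step 6 | (1S)-1,5-anhydro-1-C-(3,4-dimethoxyphenyl)-L-arabinitol | COc1ccc(cc1OC)[C@@H]1OC[C@H](O)[C@H](O)[C@H]1O
F4 | step 6 | (1S)-1,5-anhydro-1-C-(3,4-dimethoxyphenyl)-3-O-(4-methylbenzenesulfonyl)-L-arabinitol | COc1ccc(cc1OC)[C@@H]1OC[C@H](O)[C@H](OS(=O)(=O)c2ccc(C)cc2)[C@H]1O
F5 | step 6 | (1S)-1,5-anhydro-2-O-benzoyl-1-C-(3,4-dimethoxyphenyl)-3-O-(4-methylbenzenesulfonyl)-L-arabinitol | COc1ccc(cc1OC)[C@@H]1OC[C@H](O)[C@H](OS(=O)(=O)c2ccc(C)cc2)[C@H]1OC(=O)c1ccccc1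
F6 | step 6 | (1S)-1,5-anhydro-2-O-benzoyl-4-O-(tert-butyldimethylsilyl)-1-C-(3,4-dimethoxyphenyl)-3-O-(4-methylbenzenesulfonyl)-L-arabinitol | COc1ccc(cc1OC)[C@@H]1OC[C@H](O[Si](C)(C)C(C)(C)C)[C@H](OS(=O)(=O)c2ccc(C)cc2)[C@H]1OC(=O)c1ccccc1
F7 | step 10 | (3R,4S,5R)-5-(3,4-dimethoxyphenyl)-4-(hydroxymethyl)oxolan-3-ol | OC[C@H]1[C@@H](O)CO[C@H]1c1ccc(OC)c(OC)c1
A1 | alternative 1 | (1R,2R)-1-(3,4-dimethoxyphenyl)-2-ethenylpropane-1,3-diol | OC[C@@H](C=C)[C@@H](O)c1ccc(OC)c(OC)c1
A2 | alternative 1 | (1R,2R)-1-(3,4-dimethoxyphenyl)-2-[(2R)-oxiran-2-yl]propane-1,3-diol | OC[C@@H]([C@@H]1CO1)[C@@H](O)c1ccc(OC)c(OC)c1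
A3 | alternative 2 | methyl 2-(3,4-dimethoxyphenyl)-4-oxooxolane-3-carboxylate (racemic) | COC(=O)C1C(=O)COC1c1ccc(OC)c(OC)c1
A4 | alternative 2 | methyl (2R,3S,4R)-2-(3,4-dimethoxyphenyl)-4-hydroxyoxolane-3-carboxylate | COC(=O)[C@H]1[C@@H](O)CO[C@H]1c1ccc(OC)c(OC)c1
A5 | alternative 3 | (5R)-2-(3,4-dimethoxyphenyl)-5-[(triisopropylsilyl)oxy]-4,5-dihydro-1,3-dioxepine | COc1ccc(cc1OC)C1OC[C@H](O[Si](C(C)C)(C(C)C)C(C)C)C=CO1
A6 | alternative 3 | (2R,3R,4R)-2-(3,4-dimethoxyphenyl)-4-[(triisopropylsilyl)oxy]oxolane-3-carbaldehyde | O=C[C@H]1[C@@H](O[Si](C(C)C)(C(C)C)C(C)C)CO[C@H]1c1ccc(OC)c(OC)c1
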